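Read two times off the earlier runs, then take their ratio.

| setting | ash | cedar | east | north-west |
|---|---|---|---|---|
| substrate | 39 mM (fed, over 50 s) | 180 mM (fed, over 50 s) | 33 mM (fed, over 50 s) | 120 mM |
| gas phase | 4.6 mM (held) | 4.6 mM (held) | 4.6 mM (held) | 4.6 mM |
| remark | run made earlier | run made earlier |  | everything together at the start |
| time |  |  | 30 min | 10 min |

| run | time / min | target / % | substrate / % |
|---|---|---|---|
| ash | 5.00 | 9.0 | 89.6 |
| ash | 10.0 | 18.3 | 82.2 |
| ash | 15.0 | 23.7 | 74.7 |
| ash | 20.0 | 27.4 | 68.0 |
| cedar | 2.50 | 4.0 | 95.4 |
| cedar | 8.00 | 14.0 | 86.0 |
| cedar | 15.0 | 22.5 | 75.1 |
| cedar | 20.0 | 26.4 | 68.9 |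

(scatter of a reading: 0.5 percentage points)

- at the start none of the gas is dissolved
- what was read earlier has a scatter of 0.5 percentage points, one standard deviation
- candidate steps: dissolved gas + target -> over-reacted product; gas phase <-> dissolved gas; substrate + dissolved gas <-> target

- the winner by amount of target, in percent of the substrate charged; "neither" if no more than 2 percentage points parts them (east / north-west / neither)
- how much target is there at the end, in percent of the substrate charged: east
- how much target is there at the end, in percent of the substrate charged: north-west

Start with substrate. Cedar carries 4.62 times the charge of ash, yet at 20.0 min it keeps 68.9% of its substrate against 68.0% in ash. So treat the loss as pseudo-first-order and reckon each flask in percent of its own charge. Divide the ash time by the natural log of charge over substrate left: this gives the substrate time constant, τA = 51.9 min, far longer than the 50 s feed.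

Next take the gap in the ash balance at that time, 4.6 percentage points. Divide the time integral of target, summed from its readings, by this gap to get the time constant of target, τP = 70.3 min.

Their ratio is the selectivity factor s = τP/τA = 1.36. As my own estimate, take substrate to target and target onward as two first-order steps in series; then target, as a fraction of the charge, is P = s/(s − 1)·[exp(−t/τP) − exp(−t/τA)]. So I put east at 35.0% and north-west at 16.3%, a gap wider than the margin.

The forecast names east, with 33.5% against 17.5%, and says of north-west: “Adding everything at the start trades the feed delay for a brief gas lag”. Its east lies below mine, and its north-west lies above mine.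

The flask gives 33.2% in east and 17.7% in north-west, so east wins.

    dissolved gas + target → over-reacted product (k = 2.70 L mol⁻¹ min⁻¹)
    gas phase ⇌ dissolved gas, rate k2*(csat - [dissolved gas]) (kL = 29.0 min⁻¹)
    substrate + dissolved gas ⇌ target (K = 280 L mol⁻¹, k = 5.10 L mol⁻¹ min⁻¹)

Dosing made no difference to east, and the slowness of the gas passage none to north-west, where dissolved gas stands at 4.52 mM at 5.00 min. Carry s to east: the estimate of 35.0% stands 1.8 points above the 33.2% in the flask. Now read the north-west flask later, at 25 min, with its amounts held: the same estimate gives 31.7%, and the flask has substrate at 63.3%, over-reacted product at 5.83%, and target at 30.9%.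

(The readings come from a simulation with constants of no real substance; the scatter is artificial.)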